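## Analysis of the target

Numbering used throughout: C1–C10 are the decalin carbons, C11 is the formyl carbon on C9, C12 is the ester carbon on C8; β is the face of the C10 methyl, α the opposite face.

- Target 32 is a trans-fused decalin. Ring A (C1–C5, C10) is a saturated cyclohexane; ring B (C5–C10) is a cyclohexene whose C7=C8 bond is conjugated with the C12 methyl ester.
- It has six contiguous stereocentres: the C10 methyl is β, H-5 is α, the C9 formyl group is β and equatorial, the C1 hydroxyl is α and axial, the C3 chlorine is β and equatorial, and C4 carries an axial β-methyl and an equatorial α-chain CH2–CH=CH–CMe2OH with an E double bond.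
- The 4β- and 10β-methyl groups are 1,3-diaxial, and the 1α-hydroxyl is syn-axial to H-3α and H-5α.
- Sensitive groups are the β,γ-unsaturated aldehyde (C9 can epimerise and the double bond can move), the tertiary allylic alcohol (ionises with acid), and the C11/C12 pair, which lactonises whenever C11 is at the alcohol level.
- The synthesis is hard because C5 sits between two quaternary carbons, the secondary chloride is neopentyl (substitution with inversion is not available), and several alkenes must be told apart late in the route.
- The strategy rests on one feature: C6 is the γ-carbon of the C8 ester dienolate and C5 is the β-carbon of a C3 ketone. With C1=C2 and C4=C5 both present, C10 is the prochiral 4-position of a 4,4-disubstituted cyclohexadienone, so forming C5–C6 builds ring B with its enoate in place and makes C10 stereogenic by the choice of enone arm.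

## Retrosynthetic reasoning

**C11 oxidation level.** 32 is taken back to triol 31 and its silyl ether 30. The aldehyde is epimerisable and is made last by selective oxidation of the primary alcohol.

**Side-chain alkene.** The E-disubstituted C=C of 30 is cut by cross-metathesis into allyl compound 28 and 29. An allyl group is the only C3 unit that can be placed on a quaternary C4 by enolate chemistry.

**C3–H and C5–H bonds.** 28 comes from 27, and 27 from the chlorodiene 26 by addition of hydrogen to C2=C3 and C5=C6 from the α face. The 1α-hydroxyl is allylic to one bond and homoallylic to the other, so one directed hydrogenation should set both the equatorial chloride and the trans ring fusion. The allyl group is masked as its dibromide (26 from 25) during this step.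

**C3–Cl bond.** The chloroalkene 25 is traced through 24 and enol triflate 23 to ketone 22 and hydroxy ketone 21. C4 is quaternary, so the ketone can enolise only toward C2, and the neopentyl chloride is made from an sp2 carbon instead of by substitution.

**C1–O bond.** 21 comes from epoxy ketone 20 and this from enone 19. Nucleophilic epoxidation anti to the C10 methyl followed by reductive opening places oxygen at C1 with the axial α configuration.

**C4 substituents and the C4=C5 bond.** 19 is cut at the C4–allyl bond into trienone 17 and 18. 17 comes from 16 by dehydrogenation, and 16 from 15 by C-methylation. Passing through C4=C5 allows alkylation of an extended enolate anti to the C10 methyl. It also removes the C5 configuration left by the ring closure.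

**C5–C6 bond (key disconnection).** 15 is opened between C5 and C6 to dienone 14. A tether on C10 can reach C5 only on the face that carries C9, so the closure gives the cis-fused adduct. The closure is therefore asked only for ring B and for the C10 configuration; C5 is set later, as described above.

**C7=C8 bond.** 14 comes from aldol adduct 12 (via 13), which is cut between C7 and C8 into ester 10 and 11.

**Dienone and ester.** 10 comes from enone 9 by dehydrogenation, and 9 from malonate 8 by loss of one ester group.

**Ring A carbons.** 8 is cut by a Robinson annulation into aldehyde 5 and 6. The α-carbon of the aldehyde becomes C10.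

**C9–C10 bond and C9 configuration.** 5 is cut by a Michael disconnection into 4 and alkylidene malonate 3, itself from 1 and 2. This is the only step that needs an external source of chirality.

## Alternatives that were turned down

**Alternative 1:** Both rings are disconnected at C5–C10 and C8–C9 by an intramolecular Diels–Alder reaction. In the forward direction a chiral secondary-amine salt activates the enal of an achiral open-chain substrate, and the C5–C8 diene adds across C9=C10 to give the trans-fused hexalin A1.
- For: two rings and the C5, C9 and C10 centres come from achiral material in one catalytic step, and the trans fusion is set directly. On this point it is stronger than the chosen route, which has to set C5 a second time.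
- Against: the dienophile is β,β-disubstituted and must form the quaternary C10, which is slow under iminium activation. In A1 the ring B alkene is at C6=C7 and C8 carries an ether instead of the ester, so a double-bond shift and two oxidation-level changes follow. Ring A arrives as a C3=C4 alkene; turning it into the C4 quaternary centre with an allyl group plus a 3β-chloride has no direct solution.
- Comparison: the chosen strategy gives ring B in its final pattern with C11 and C12 already differentiated, and keeps an enone for the ring A work.

**Alternative 2:** C3–Cl, C4–C5 and C9–C10 are disconnected in a chloriranium-initiated bicyclisation of an acyclic polyene β-keto ester, giving the trans-decalin A2.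
- For: the equatorial chloride, the C4 quaternary centre and the trans fusion appear in one step. No chloroalkene has to be hydrogenated. On these points it is stronger and shorter.
- Against: the chlorine donor must choose one trisubstituted alkene out of three alkenes. The C4 configuration depends on a geometrically pure alkene that differs only in methyl versus allyl. The silyloxy stereocentre at C1 must stand axial in the chair transition state and must alone control the facial sense. Chloronium cyclisations are prone to partial cyclisation and elimination. A2 also has the ketone at C8 and the ester at C9, so a one-carbon introduction at C8 and a reduction at C9 are still needed.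
- Comparison: the chosen strategy offers a catalytic asymmetric entry from one easily set centre and the correct C8/C9 carbon pattern from the start.

**Alternative 3:** Ring B is made by one-carbon insertion. A diazoacetic ester and a boron Lewis acid expand a ring-A-complete trans-hydrindanone at its C9 ketone, with migration of the C7 methylene, to the β-keto ester A3.
- For: ring A, with chloride and ring fusion, is settled before ring B is touched, and the ester carbon is placed on C8 directly. On securing the ring fusion early it is as strong as alternative 2.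
- Against: the hydrindanone carries all the hard parts of the molecule (neopentyl chloride, C4 quaternary centre) and is itself an unsolved target. The ketone is flanked by the quaternary C10, which slows the addition. A3 still lacks C11 and has its unsaturation at C8=C9, so a carbon must be added at C9 with β configuration and the double bond moved to C7=C8.
- Comparison: the chosen strategy has C11 in place from the first step and closes ring B complete.

Key step: step 8

## Route

Assumption: the (S)-diarylprolinol silyl ether is taken to add to alkylidene malonate 3 with the same topicity it shows toward nitroalkenes, giving (2R,3R)-5; if the sense at C9 is the opposite, the (R)-catalyst is used and nothing else changes.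

Step 1
Reactants: 1 (tert-butyldimethylsilyloxy)acetaldehyde; 2 dimethyl malonate
Product: 3 dimethyl 2-[2-(tert-butyldimethylsilyloxy)ethylidene]malonate
Conditions: piperidine (10 mol %), AcOH (10 mol %), 4 Å MS, toluene, 0 → 23 °C
Reagents that add atoms: none
Why: Knoevenagel condensation of an unhindered aldehyde with a malonate under buffered amine catalysis; sieves remove water and the mild buffer should limit isomerisation to the enol ether.

Step 2
Reactants: 3 dimethyl 2-[2-(tert-butyldimethylsilyloxy)ethylidene]malonate; 4 propanal
Product: 5 dimethyl 2-[(2R,3R)-1-(tert-butyldimethylsilyloxy)-3-methyl-4-oxobutan-2-yl]malonate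
Conditions: (S)-α,α-diphenylprolinol trimethylsilyl ether (20 mol %), PhCO2H (20 mol %), 4 (3 equiv), toluene, 4 °C
Reagents that add atoms: none
Why: Enamine-catalysed Michael addition of an aldehyde to an alkylidene malonate; the shielded enamine face and the synclinal approach of the acceptor should set C9 (R). The aldehyde α-centre is lost later, so the minor diastereomer is removed here by chromatography because it would become the enantiomer after step 5.

Step 3
Reactants: 5 dimethyl 2-[(2R,3R)-1-(tert-butyldimethylsilyloxy)-3-methyl-4-oxobutan-2-yl]malonate; 6 methyl vinyl ketone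
Product: 8 dimethyl 2-[(1S)-2-(tert-butyldimethylsilyloxy)-1-(1-methyl-4-oxocyclohex-2-en-1-yl)ethyl]malonate (both epimers at the ring carbon), via keto aldehyde 7 (not isolated)
Conditions: 6 (1.5 equiv), pyrrolidine (30 mol %), AcOH (30 mol %), toluene, 23 → 70 °C
Reagents that add atoms: none
Why: Robinson annulation in its enamine form: the aldehyde enamine adds to the enone and the keto aldehyde closes by amine-catalysed aldol condensation. Under the buffered conditions the hindered tertiary malonate C–H should stay un-ionised; the new quaternary centre has no stereochemical consequence.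

Step 4
Reactants: 8 dimethyl 2-[(1S)-2-(tert-butyldimethylsilyloxy)-1-(1-methyl-4-oxocyclohex-2-en-1-yl)ethyl]malonate
Product: 9 methyl (3S)-4-(tert-butyldimethylsilyloxy)-3-(1-methyl-4-oxocyclohex-2-en-1-yl)butanoate (both epimers at the ring carbon)
Conditions: LiCl, H2O, DMSO, 140 °C
Reagents that add atoms: none
Why: Krapcho dealkoxycarbonylation (chloride demethylates one ester, the carboxylate loses CO2); the neutral medium should spare the enone and the silyl ether.

Step 5
Reactants: 9 methyl (3S)-4-(tert-butyldimethylsilyloxy)-3-(1-methyl-4-oxocyclohex-2-en-1-yl)butanoate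
Product: 10 methyl (3S)-4-(tert-butyldimethylsilyloxy)-3-(1-methyl-4-oxocyclohexa-2,5-dien-1-yl)butanoate
Conditions: IBX (2.5 equiv), DMSO, 70 °C
Reagents that add atoms: none
Why: IBX dehydrogenation of a ketone through its enol gives the cross-conjugated dienone. The ring carbon stops being stereogenic, so both epimers converge, and the ester is not enolised under these conditions.

Step 6
Reactants: 10 methyl (3S)-4-(tert-butyldimethylsilyloxy)-3-(1-methyl-4-oxocyclohexa-2,5-dien-1-yl)butanoate; 11 acetaldehyde
Product: 12 methyl (3S)-4-(tert-butyldimethylsilyloxy)-2-(1-hydroxyethyl)-3-(1-methyl-4-oxocyclohexa-2,5-dien-1-yl)butanoate (mixture at C2 and at the carbinol carbon)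
Conditions: LiN(SiMe3)2, THF, −78 °C; 11 (3 equiv); AcOH, −78 °C
Reagents that add atoms: none
Why: Ester enolate aldol addition; the dienone has no enolisable hydrogen and the hindered silylamide should not add to it. The two new centres are removed in step 7.

Step 7
Reactants: 12 methyl (3S)-4-(tert-butyldimethylsilyloxy)-2-(1-hydroxyethyl)-3-(1-methyl-4-oxocyclohexa-2,5-dien-1-yl)butanoate
Product: 14 methyl (2E)-2-[(1R)-2-(tert-butyldimethylsilyloxy)-1-(1-methyl-4-oxocyclohexa-2,5-dien-1-yl)ethyl]but-2-enoate, via mesylate 13 (not isolated)
Conditions: MsCl, Et3N, CH2Cl2, 0 °C; then DBU, 23 °C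
Reagents that add atoms: none
Why: Mesylation and E1cB elimination give the trisubstituted enoate, the E isomer being favoured; either geometry would serve because it is lost in the dienolate. The amidine is too weak to remove the γ-hydrogen, so 14 can be isolated.

Step 8
Reactants: 14 methyl (2E)-2-[(1R)-2-(tert-butyldimethylsilyloxy)-1-(1-methyl-4-oxocyclohexa-2,5-dien-1-yl)ethyl]but-2-enoate
Product: 15 methyl 9β-(tert-butyldimethylsilyloxymethyl)-10β-methyl-3-oxo-5β-H-decalin-1,7-diene-8-carboxylate (cis-fused)
Conditions: KN(SiMe3)2 (1.1 equiv), THF (0.02 M), −78 → −40 °C; AcOH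
Reagents that add atoms: none
Why: Proposed new method: KN(SiMe3)2 removes a γ-hydrogen (C6) of the ethylidene ester, and the γ-carbon of the potassium dienolate adds to C5 of one enone arm, leaving the C3–C4 enolate that is protonated on quench. The closest known reactions are desymmetrising intramolecular Michael additions of stabilised carbanions to 4,4-disubstituted cyclohexadienones and γ-selective vinylogous Michael additions of ester dienolates; their combination on a plain enoate is without direct precedent. Ring B closes in a 6-exo-trig mode, and attack through the α-carbon C8 would need a four-membered ring, so the tether enforces γ-selectivity. C10 becomes stereogenic through the choice of arm: allylic 1,3-strain with the dienolate oxygens should keep C9–H in the dienolate plane and the silyloxymethyl group pseudo-axial, and in that arrangement the arm attacked is the one that gives the 9β,10β relationship of the target. C5 is fixed by the tether: the new bond must be axial on ring A and on the face that carries C9, so H-5 ends cis to the C10 methyl. This centre is not relied upon; it returns to sp2 in step 10 and is set again in step 18. An amidine base is not used because it cannot reach the γ-C–H of a simple enoate, and high dilution should suppress addition between molecules.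

Step 9
Reactants: 15 methyl 9β-(tert-butyldimethylsilyloxymethyl)-10β-methyl-3-oxo-5β-H-decalin-1,7-diene-8-carboxylate
Product: 16 methyl 9β-(tert-butyldimethylsilyloxymethyl)-4,10β-dimethyl-3-oxo-5β-H-decalin-1,7-diene-8-carboxylate (both C4 epimers)
Conditions: LiN(iPr)2, THF, −78 °C; MeI, −78 → −40 °C
Reagents that add atoms: iodomethane, CI
Why: Kinetic α′-deprotonation of the enone (C4 is the only sp3 position next to the ketone) and C-methylation; the C4 configuration does not matter because it is removed in step 10.

Step 10
Reactants: 16 methyl 9β-(tert-butyldimethylsilyloxymethyl)-4,10β-dimethyl-3-oxo-5β-H-decalin-1,7-diene-8-carboxylate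
Product: 17 methyl 9β-(tert-butyldimethylsilyloxymethyl)-4,10β-dimethyl-3-oxodecalin-1,4,7-triene-8-carboxylate
Conditions: IBX (3 equiv), DMSO, 70 °C
Reagents that add atoms: none
Why: IBX dehydrogenation through the C3–C4 enol introduces C4=C5 and gives the bicyclic cross-conjugated dienone; the endocyclic tetrasubstituted enone is expected over the exocyclic methylene isomer. The C4 and C5 centres are erased, so the ring fusion can be set later from the α face.

Step 11
Reactants: 17 methyl 9β-(tert-butyldimethylsilyloxymethyl)-4,10β-dimethyl-3-oxodecalin-1,4,7-triene-8-carboxylate; 18 allyl bromide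
Product: 19 methyl 4α-allyl-9β-(tert-butyldimethylsilyloxymethyl)-4β,10β-dimethyl-3-oxodecalin-1,5,7-triene-8-carboxylate
Conditions: KN(SiMe3)2, THF, −78 °C; 18 (2 equiv), −78 → 0 °C
Reagents that add atoms: none
Why: Deconjugative α-alkylation of an extended enolate: the doubly activated C6–H is removed, and C-allylation at C4 (the α-carbon of the ketone dienolate) moves the double bond to C5=C6. The allyl group should enter anti to the pseudo-axial C10 methyl, as is usual for 4-substituted 4-en-3-ones, giving 4α-allyl and 4β-methyl.

Step 12
Reactants: 19 methyl 4α-allyl-9β-(tert-butyldimethylsilyloxymethyl)-4β,10β-dimethyl-3-oxodecalin-1,5,7-triene-8-carboxylate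
Product: 20 methyl 4α-allyl-9β-(tert-butyldimethylsilyloxymethyl)-1α,2α-epoxy-4β,10β-dimethyl-3-oxodecalin-5,7-diene-8-carboxylate
Conditions: t-BuOOH (decane solution), DBU, CH2Cl2, 0 → 23 °C
Reagents that add atoms: tert-butyl hydroperoxide, CC(C)(C)OO
Why: Weitz–Scheffer nucleophilic epoxidation of the enone; the peroxide should add to C1 anti to the adjacent axial C10 methyl, as in steroidal 1-en-3-ones, giving the 1α,2α-epoxide. The dienoate is much less electrophilic and there is no acidic hydrogen left.

Step 13
Reactants: 20 methyl 4α-allyl-9β-(tert-butyldimethylsilyloxymethyl)-1α,2α-epoxy-4β,10β-dimethyl-3-oxodecalin-5,7-diene-8-carboxylate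
Product: 21 methyl 4α-allyl-9β-(tert-butyldimethylsilyloxymethyl)-1α-hydroxy-4β,10β-dimethyl-3-oxodecalin-5,7-diene-8-carboxylate
Conditions: (PhSe)2, NaBH4, EtOH (premixed); AcOH; 20, 0 → 23 °C
Reagents that add atoms: none
Why: Selenolate-mediated reductive opening of an α,β-epoxy ketone to the β-hydroxy ketone; the C1–O bond is not touched, so the 1α configuration is kept. The buffered medium should avoid dehydration.

Step 14
Reactants: 21 methyl 4α-allyl-9β-(tert-butyldimethylsilyloxymethyl)-1α-hydroxy-4β,10β-dimethyl-3-oxodecalin-5,7-diene-8-carboxylate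
Product: 22 methyl 4α-allyl-9β-(tert-butyldimethylsilyloxymethyl)-4β,10β-dimethyl-3-oxo-1α-(trimethylsilyloxy)decalin-5,7-diene-8-carboxylate
Conditions: Me3SiOTf, 2,6-lutidine, CH2Cl2, −78 °C
Reagents that add atoms: trimethylsilyl trifluoromethanesulfonate, C[Si](C)(C)OS(=O)(=O)C(F)(F)F
Why: Silylation of the hindered β-hydroxyl so that enolisation in step 15 cannot start a retro-aldol cleavage; the trimethylsilyl group is chosen because it can later be removed without loss of the primary tert-butyldimethylsilyl ether.

Step 15
Reactants: 22 methyl 4α-allyl-9β-(tert-butyldimethylsilyloxymethyl)-4β,10β-dimethyl-3-oxo-1α-(trimethylsilyloxy)decalin-5,7-diene-8-carboxylate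
Product: 23 methyl 4α-allyl-9β-(tert-butyldimethylsilyloxymethyl)-4β,10β-dimethyl-3-(trifluoromethylsulfonyloxy)-1α-(trimethylsilyloxy)decalin-2,5,7-triene-8-carboxylate
Conditions: KN(SiMe3)2 added to 22 and PhNTf2, THF, −78 °C
Reagents that add atoms: N-phenylbis(trifluoromethanesulfonimide), O=S(=O)(N(c1ccccc1)S(=O)(=O)C(F)(F)F)C(F)(F)F
Why: Enol triflate formation; C4 is quaternary, so the ketone can enolise only toward C2. Low temperature and trapping in situ should suppress β-elimination of the silyloxide.

Step 16
Reactants: 23 methyl 4α-allyl-9β-(tert-butyldimethylsilyloxymethyl)-4β,10β-dimethyl-3-(trifluoromethylsulfonyloxy)-1α-(trimethylsilyloxy)decalin-2,5,7-triene-8-carboxylate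
Product: 25 methyl 4α-allyl-9β-(tert-butyldimethylsilyloxymethyl)-3-chloro-1α-hydroxy-4β,10β-dimethyldecalin-2,5,7-triene-8-carboxylate, via trimethylsilyl ether 24 (not isolated)
Conditions: Ni(cod)2 (zerovalent nickel, 10 mol %), LiCl (3 equiv), DMA/THF, 23 °C; then K2CO3, MeOH, 0 °C
Reagents that add atoms: lithium chloride, [Li+].[Cl-]
Why: Nickel-catalysed conversion of an enol triflate into an alkenyl chloride (oxidative addition of the C–O bond, triflate/chloride exchange, C–Cl reductive elimination). Basic methanol then removes only the trimethylsilyl ether.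

Step 17
Reactants: 25 methyl 4α-allyl-9β-(tert-butyldimethylsilyloxymethyl)-3-chloro-1α-hydroxy-4β,10β-dimethyldecalin-2,5,7-triene-8-carboxylate
Product: 26 methyl 9β-(tert-butyldimethylsilyloxymethyl)-3-chloro-4α-(2,3-dibromopropyl)-1α-hydroxy-4β,10β-dimethyldecalin-2,5,7-triene-8-carboxylate (both epimers at the CHBr carbon)
Conditions: pyridinium tribromide (1.05 equiv), CH2Cl2, −40 °C
Reagents that add atoms: pyridinium tribromide, [Br-].BrBr.c1cc[nH+]cc1
Why: Electrophilic bromination of the only unhindered, electronically normal alkene; the chloroalkene and the diene ester are electron-poor and flanked by quaternary carbons. The dibromide masks the allyl group for step 18.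

Step 18
Reactants: 26 methyl 9β-(tert-butyldimethylsilyloxymethyl)-3-chloro-4α-(2,3-dibromopropyl)-1α-hydroxy-4β,10β-dimethyldecalin-2,5,7-triene-8-carboxylate
Product: 27 methyl 9β-(tert-butyldimethylsilyloxymethyl)-3β-chloro-4α-(2,3-dibromopropyl)-1α-hydroxy-4β,10β-dimethyl-5α-H-decalin-7-ene-8-carboxylate
Conditions: [Ir(cod)(PCy3)(py)]PF6 (15 mol %), H2 (4 atm), CH2Cl2, 23 °C
Reagents that add atoms: none
Why: Hydroxyl-directed homogeneous hydrogenation: iridium bound to the axial 1α-hydroxyl should deliver hydrogen to the α face of the allylic C2=C3 chloroalkene and of the homoallylic C5=C6 bond, giving H-3α (chloride β, equatorial) and H-5α (trans fusion). The remote C7=C8 bond is conjugated with the ester and has no directing group, so it is expected to remain; cationic iridium catalysts are known to reduce chloroalkenes without loss of chlorine.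

Step 19
Reactants: 27 methyl 9β-(tert-butyldimethylsilyloxymethyl)-3β-chloro-4α-(2,3-dibromopropyl)-1α-hydroxy-4β,10β-dimethyl-5α-H-decalin-7-ene-8-carboxylate
Product: 28 methyl 4α-allyl-9β-(tert-butyldimethylsilyloxymethyl)-3β-chloro-1α-hydroxy-4β,10β-dimethyl-5α-H-decalin-7-ene-8-carboxylate
Conditions: Zn dust, AcOH, EtOH, 23 °C
Reagents that add atoms: none
Why: Zinc-mediated reductive 1,2-debromination regenerates the alkene; the secondary alkyl chloride and the enoate are inert to zinc under these conditions.

Step 20
Reactants: 28 methyl 4α-allyl-9β-(tert-butyldimethylsilyloxymethyl)-3β-chloro-1α-hydroxy-4β,10β-dimethyl-5α-H-decalin-7-ene-8-carboxylate; 29 2-methylbut-3-en-2-ol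
Product: 30 methyl 9β-(tert-butyldimethylsilyloxymethyl)-3β-chloro-1α-hydroxy-4α-[(2E)-4-hydroxy-4-methylpent-2-en-1-yl]-4β,10β-dimethyl-5α-H-decalin-7-ene-8-carboxylate
Conditions: second-generation Grubbs catalyst (H2IMes)(PCy3)Cl2Ru=CHPh (5 mol %), 29 (10 equiv), CH2Cl2, 40 °C
Reagents that add atoms: none
Why: Olefin cross-metathesis of a terminal alkene with a hindered tertiary allylic alcohol, which does not homodimerise readily and should give the E alkene; the trisubstituted enoate does not take part.

Step 21
Reactants: 30 methyl 9β-(tert-butyldimethylsilyloxymethyl)-3β-chloro-1α-hydroxy-4α-[(2E)-4-hydroxy-4-methylpent-2-en-1-yl]-4β,10β-dimethyl-5α-H-decalin-7-ene-8-carboxylate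
Product: 31 methyl 3β-chloro-1α-hydroxy-9β-(hydroxymethyl)-4α-[(2E)-4-hydroxy-4-methylpent-2-en-1-yl]-4β,10β-dimethyl-5α-H-decalin-7-ene-8-carboxylate
Conditions: HF·pyridine, pyridine, THF, 0 °C
Reagents that add atoms: none
Why: Fluoride cleavage of the primary silyl ether; the buffered, nearly neutral medium is chosen to avoid lactonisation onto the ester and ionisation of the tertiary allylic alcohol.

Step 22
Reactants: 31 methyl 3β-chloro-1α-hydroxy-9β-(hydroxymethyl)-4α-[(2E)-4-hydroxy-4-methylpent-2-en-1-yl]-4β,10β-dimethyl-5α-H-decalin-7-ene-8-carboxylate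
Product: 32 methyl 3β-chloro-9β-formyl-1α-hydroxy-4α-[(2E)-4-hydroxy-4-methylpent-2-en-1-yl]-4β,10β-dimethyl-5α-H-decalin-7-ene-8-carboxylate (CNP0167913.1)
Conditions: TEMPO (10 mol %), PhI(OAc)2, CH2Cl2, 23 °C
Reagents that add atoms: none
Why: Oxoammonium oxidation, selective for the primary alcohol over the hindered axial secondary and the tertiary alcohols; the neutral conditions should leave C9 and the position of the double bond unchanged.

## Compound list

1 | (tert-butyldimethylsilyloxy)acetaldehyde | O=CCO[Si](C)(C)C(C)(C)C | starting material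
2 | dimethyl malonate | COC(=O)CC(=O)OC | starting material
3 | dimethyl 2-[2-(tert-butyldimethylsilyloxy)ethylidene]malonate | COC(=O)C(=CCO[Si](C)(C)C(C)(C)C)C(=O)OC | intermediate
4 | propanal | CCC=O | starting material
5 | dimethyl 2-[(2R,3R)-1-(tert-butyldimethylsilyloxy)-3-methyl-4-oxobutan-2-yl]malonate | O=C[C@H](C)[C@@H](CO[Si](C)(C)C(C)(C)C)C(C(=O)OC)C(=O)OC | intermediate
6 | methyl vinyl ketone (but-3-en-2-one) | CC(=O)C=C | starting material
7 | dimethyl 2-[(2S)-1-(tert-butyldimethylsilyloxy)-3-formyl-3-methyl-6-oxoheptan-2-yl]malonate (keto aldehyde, both C3 epimers) | O=CC(C)(CCC(C)=O)[C@@H](CO[Si](C)(C)C(C)(C)C)C(C(=O)OC)C(=O)OC | intermediate (not isolated)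
8 | dimethyl 2-[(1S)-2-(tert-butyldimethylsilyloxy)-1-(1-methyl-4-oxocyclohex-2-en-1-yl)ethyl]malonate (both epimers at the ring carbon) | COC(=O)C(C(=O)OC)[C@H](CO[Si](C)(C)C(C)(C)C)C1(C)CCC(=O)C=C1 | intermediate
9 | methyl (3S)-4-(tert-butyldimethylsilyloxy)-3-(1-methyl-4-oxocyclohex-2-en-1-yl)butanoate (both epimers at the ring carbon) | COC(=O)C[C@H](CO[Si](C)(C)C(C)(C)C)C1(C)CCC(=O)C=C1 | intermediate
10 | methyl (3S)-4-(tert-butyldimethylsilyloxy)-3-(1-methyl-4-oxocyclohexa-2,5-dien-1-yl)butanoate | COC(=O)C[C@H](CO[Si](C)(C)C(C)(C)C)C1(C)C=CC(=O)C=C1 | intermediate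
11 | acetaldehyde | CC=O | starting material
12 | methyl (3S)-4-(tert-butyldimethylsilyloxy)-2-(1-hydroxyethyl)-3-(1-methyl-4-oxocyclohexa-2,5-dien-1-yl)butanoate (mixture at C2 and the carbinol carbon) | COC(=O)C(C(C)O)[C@H](CO[Si](C)(C)C(C)(C)C)C1(C)C=CC(=O)C=C1 | intermediate
13 | methanesulfonate of 12 | COC(=O)C(C(C)OS(C)(=O)=O)[C@H](CO[Si](C)(C)C(C)(C)C)C1(C)C=CC(=O)C=C1 | intermediate (not isolated)
14 | methyl (2E)-2-[(1R)-2-(tert-butyldimethylsilyloxy)-1-(1-methyl-4-oxocyclohexa-2,5-dien-1-yl)ethyl]but-2-enoate | C/C=C(/C(=O)OC)[C@H](CO[Si](C)(C)C(C)(C)C)C1(C)C=CC(=O)C=C1 | intermediate (key-step precursor)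
15 | methyl 9β-(tert-butyldimethylsilyloxymethyl)-10β-methyl-3-oxo-5β-H-decalin-1,7-diene-8-carboxylate (cis-fused) | COC(=O)C1=CC[C@@H]2CC(=O)C=C[C@]2(C)[C@H]1CO[Si](C)(C)C(C)(C)C | intermediate (key-step product)
16 | methyl 9β-(tert-butyldimethylsilyloxymethyl)-4,10β-dimethyl-3-oxo-5β-H-decalin-1,7-diene-8-carboxylate (both C4 epimers) | COC(=O)C1=CC[C@@H]2C(C)C(=O)C=C[C@]2(C)[C@H]1CO[Si](C)(C)C(C)(C)C | intermediate
17 | methyl 9β-(tert-butyldimethylsilyloxymethyl)-4,10β-dimethyl-3-oxodecalin-1,4,7-triene-8-carboxylate | COC(=O)C1=CCC2=C(C)C(=O)C=C[C@]2(C)[C@H]1CO[Si](C)(C)C(C)(C)C | intermediate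
18 | allyl bromide | C=CCBr | starting material
19 | methyl 4α-allyl-9β-(tert-butyldimethylsilyloxymethyl)-4β,10β-dimethyl-3-oxodecalin-1,5,7-triene-8-carboxylate | COC(=O)C1=CC=C2[C@](C)(CC=C)C(=O)C=C[C@]2(C)[C@H]1CO[Si](C)(C)C(C)(C)C | intermediate
20 | methyl 4α-allyl-9β-(tert-butyldimethylsilyloxymethyl)-1α,2α-epoxy-4β,10β-dimethyl-3-oxodecalin-5,7-diene-8-carboxylate | COC(=O)C1=CC=C2[C@](C)(CC=C)C(=O)[C@@H]3O[C@@H]3[C@]2(C)[C@H]1CO[Si](C)(C)C(C)(C)C | intermediate
21 | methyl 4α-allyl-9β-(tert-butyldimethylsilyloxymethyl)-1α-hydroxy-4β,10β-dimethyl-3-oxodecalin-5,7-diene-8-carboxylate | COC(=O)C1=CC=C2[C@](C)(CC=C)C(=O)C[C@H](O)[C@]2(C)[C@H]1CO[Si](C)(C)C(C)(C)C | intermediate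
22 | methyl 4α-allyl-9β-(tert-butyldimethylsilyloxymethyl)-4β,10β-dimethyl-3-oxo-1α-(trimethylsilyloxy)decalin-5,7-diene-8-carboxylate | COC(=O)C1=CC=C2[C@](C)(CC=C)C(=O)C[C@H](O[Si](C)(C)C)[C@]2(C)[C@H]1CO[Si](C)(C)C(C)(C)C | intermediate
23 | methyl 4α-allyl-9β-(tert-butyldimethylsilyloxymethyl)-4β,10β-dimethyl-3-(trifluoromethylsulfonyloxy)-1α-(trimethylsilyloxy)decalin-2,5,7-triene-8-carboxylate | COC(=O)C1=CC=C2[C@](C)(CC=C)C(OS(=O)(=O)C(F)(F)F)=C[C@H](O[Si](C)(C)C)[C@]2(C)[C@H]1CO[Si](C)(C)C(C)(C)C | intermediate
24 | methyl 4α-allyl-9β-(tert-butyldimethylsilyloxymethyl)-3-chloro-4β,10β-dimethyl-1α-(trimethylsilyloxy)decalin-2,5,7-triene-8-carboxylate | COC(=O)C1=CC=C2[C@](C)(CC=C)C(Cl)=C[C@H](O[Si](C)(C)C)[C@]2(C)[C@H]1CO[Si](C)(C)C(C)(C)C | intermediate (not isolated)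
25 | methyl 4α-allyl-9β-(tert-butyldimethylsilyloxymethyl)-3-chloro-1α-hydroxy-4β,10β-dimethyldecalin-2,5,7-triene-8-carboxylate | COC(=O)C1=CC=C2[C@](C)(CC=C)C(Cl)=C[C@H](O)[C@]2(C)[C@H]1CO[Si](C)(C)C(C)(C)C | intermediate
26 | methyl 9β-(tert-butyldimethylsilyloxymethyl)-3-chloro-4α-(2,3-dibromopropyl)-1α-hydroxy-4β,10β-dimethyldecalin-2,5,7-triene-8-carboxylate (both epimers at the CHBr carbon) | COC(=O)C1=CC=C2[C@](C)(CC(Br)CBr)C(Cl)=C[C@H](O)[C@]2(C)[C@H]1CO[Si](C)(C)C(C)(C)C | intermediate
27 | methyl 9β-(tert-butyldimethylsilyloxymethyl)-3β-chloro-4α-(2,3-dibromopropyl)-1α-hydroxy-4β,10β-dimethyl-5α-H-decalin-7-ene-8-carboxylate (both epimers at the CHBr carbon) | COC(=O)C1=CC[C@H]2[C@](C)(CC(Br)CBr)[C@@H](Cl)C[C@H](O)[C@]2(C)[C@H]1CO[Si](C)(C)C(C)(C)C | intermediate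
28 | methyl 4α-allyl-9β-(tert-butyldimethylsilyloxymethyl)-3β-chloro-1α-hydroxy-4β,10β-dimethyl-5α-H-decalin-7-ene-8-carboxylate | COC(=O)C1=CC[C@H]2[C@](C)(CC=C)[C@@H](Cl)C[C@H](O)[C@]2(C)[C@H]1CO[Si](C)(C)C(C)(C)C | intermediate
29 | 2-methylbut-3-en-2-ol | C=CC(C)(C)O | starting material
30 | methyl 9β-(tert-butyldimethylsilyloxymethyl)-3β-chloro-1α-hydroxy-4α-[(2E)-4-hydroxy-4-methylpent-2-en-1-yl]-4β,10β-dimethyl-5α-H-decalin-7-ene-8-carboxylate | COC(=O)C1=CC[C@H]2[C@](C)(C/C=C/C(C)(C)O)[C@@H](Cl)C[C@H](O)[C@]2(C)[C@H]1CO[Si](C)(C)C(C)(C)C | intermediate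
31 | methyl 3β-chloro-1α-hydroxy-9β-(hydroxymethyl)-4α-[(2E)-4-hydroxy-4-methylpent-2-en-1-yl]-4β,10β-dimethyl-5α-H-decalin-7-ene-8-carboxylate | COC(=O)C1=CC[C@H]2[C@](C)(C/C=C/C(C)(C)O)[C@@H](Cl)C[C@H](O)[C@]2(C)[C@H]1CO | intermediate
32 | methyl 3β-chloro-9β-formyl-1α-hydroxy-4α-[(2E)-4-hydroxy-4-methylpent-2-en-1-yl]-4β,10β-dimethyl-5α-H-decalin-7-ene-8-carboxylate (CNP0167913.1) | COC(=O)C1=CC[C@H]2[C@](C)(C/C=C/C(C)(C)O)[C@@H](Cl)C[C@H](O)[C@]2(C)[C@H]1C=O | target

## Step count and least certain steps

Total step count: 22. Longest linear sequence: 22 steps (from 1 and 2 to 32); all other building blocks are commercial and enter singly.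

**Step 8 (key step, new method).** The most likely failure is that the strongly basic dienolate or the amide reacts with the cross-conjugated dienone of a second molecule, or that the two enone arms are poorly discriminated, which would give the C10 epimer. The fallback separates enolisation from bond formation and uses known chemistry. From 14, KN(SiMe3)2 with Me3SiCl present at −78 °C traps the dienolate as the trimethylsilyl dienol ether F1. The Lewis acid EtAlCl2 in CH2Cl2 at −78 °C then promotes an intramolecular vinylogous Mukaiyama–Michael addition of the same kind as the established allylsilane closures onto dienones. Aqueous work-up returns the route at 15.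

**Step 18.** The most likely failures are loss of chlorine by β-chloride elimination from an iridium alkyl, and 1,4-addition of hydrogen across the diene ester that would leave the ester out of conjugation. The fallback changes the mechanism to hydrogen-atom transfer: from 26, Mn(dpm)3 with PhSiH3 and t-BuOOH in i-PrOH. This radical hydrogenation tolerates halogen on the alkene and tends to give the thermodynamically preferred trans ring fusion and equatorial substituent. It returns at 27 and makes no new compound (F0).

**Step 11.** The extended enolate is ambident, so allylation may go to C6 or to oxygen, or show poor facial selectivity at C4. The fallback delivers the allyl group through palladium. From 17, the potassium enolate is O-acylated with allyl chloroformate to the allyl dienol carbonate F2. Pd(PPh3)4 (zerovalent palladium) in THF then brings about decarboxylative allylation, in which the π-allyl fragment recombines with the enolate at C4 anti to the C10 methyl. The route is rejoined at 19.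

**Step 3.** The free malonate C–H may add to the enone, or the amine may induce retro-Michael loss of the malonate. The fallback removes the second ester first. From 5, HC(OMe)3 and PPTS in MeOH give the dimethyl acetal F3. LiCl in wet DMSO at 140 °C gives the monoester acetal F4, and PPTS in aqueous acetone frees the aldehyde F5. With no acidic malonate left, F5 undergoes a base-catalysed Robinson annulation with 6 (KOH, MeOH) and returns at 9.

**Step 21.** The freed C11 hydroxyl may close onto the C12 ester to a five-membered lactone. The fallback accepts the lactone and reopens it. From 30, Bu4NF in THF takes desilylation and lactonisation to completion to give the lactone F6. LiOH in aqueous THF opens it to the lithium hydroxy carboxylate F7, which is not acidified but O-methylated with iodomethane in DMF. This returns at 31, which is oxidised at once.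

## Further compounds

F1 | step 8 | trimethylsilyl dienol ether of 14: methyl ketene trimethylsilyl acetal of 2-[(1R)-2-(tert-butyldimethylsilyloxy)-1-(1-methyl-4-oxocyclohexa-2,5-dien-1-yl)ethyl]but-3-enoate | C=CC(=C(OC)O[Si](C)(C)C)[C@H](CO[Si](C)(C)C(C)(C)C)C1(C)C=CC(=O)C=C1
F0 | step 18 | none | none
F2 | step 11 | allyl dienol carbonate of 17: methyl 3-(allyloxycarbonyloxy)-9β-(tert-butyldimethylsilyloxymethyl)-4,10β-dimethyldecalin-1,3,5,7-tetraene-8-carboxylate | COC(=O)C1=CC=C2C(C)=C(OC(=O)OCC=C)C=C[C@]2(C)[C@H]1CO[Si](C)(C)C(C)(C)C
F3 | step 3 | dimethyl 2-[(2R,3R)-1-(tert-butyldimethylsilyloxy)-4,4-dimethoxy-3-methylbutan-2-yl]malonate | COC(OC)[C@H](C)[C@@H](CO[Si](C)(C)C(C)(C)C)C(C(=O)OC)C(=O)OC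
F4 | step 3 | methyl (3S,4R)-3-(tert-butyldimethylsilyloxymethyl)-5,5-dimethoxy-4-methylpentanoate | COC(OC)[C@H](C)[C@@H](CO[Si](C)(C)C(C)(C)C)CC(=O)OC
F5 | step 3 | methyl (3S,4R)-3-(tert-butyldimethylsilyloxymethyl)-4-methyl-5-oxopentanoate | O=C[C@H](C)[C@@H](CO[Si](C)(C)C(C)(C)C)CC(=O)OC
F6 | step 21 | 12,11-lactone of 31 (γ-lactone between the C11 oxygen and C12) | O=C1OC[C@H]2C1=CC[C@H]3[C@](C)(C/C=C/C(C)(C)O)[C@@H](Cl)C[C@H](O)[C@]23C
F7 | step 21 | lithium 3β-chloro-1α-hydroxy-9β-(hydroxymethyl)-4α-[(2E)-4-hydroxy-4-methylpent-2-en-1-yl]-4β,10β-dimethyl-5α-H-decalin-7-ene-8-carboxylate | [Li+].[O-]C(=O)C1=CC[C@H]2[C@](C)(C/C=C/C(C)(C)O)[C@@H](Cl)C[C@H](O)[C@]2(C)[C@H]1CO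
A1 | alternative 1 | trans-fused hexalin with C9 formyl, C8 (4-methoxybenzyloxy)methyl, C1 ethylene ketal and C3=C4, C6=C7 alkenes | C(OCc1ccc(OC)cc1)[C@H]2C=C[C@H]3C(C)=CCC4(OCCO4)[C@]3(C)[C@H]2C=O
A2 | alternative 2 | methyl 4α-allyl-1α-(tert-butyldimethylsilyloxy)-3β-chloro-4β,10β-dimethyl-8-oxo-trans-decalin-9-carboxylate | O=C1CC[C@H]2[C@](C)(CC=C)[C@@H](Cl)C[C@H](O[Si](C)(C)C(C)(C)C)[C@]2(C)[C@H]1C(=O)OC
A3 | alternative 3 | methyl 4α-allyl-1α-(tert-butyldimethylsilyloxy)-3β-chloro-9-hydroxy-4β,10β-dimethyl-trans-decalin-8-ene-8-carboxylate (enol form of the β-keto ester) | COC(=O)C=1CC[C@H]2[C@](C)(CC=C)[C@@H](Cl)C[C@H](O[Si](C)(C)C(C)(C)C)[C@]2(C)C=1O
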